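**Compound numbering used throughout** ("geranyl" = (2E)-3,7-dimethylocta-2,6-dien-1-yl)

1 2,4-dihydroxybenzaldehyde · 2 2,4-bis(methoxymethoxy)benzaldehyde · 3 geranyl bromide · 4, 5, 6 lithium α-amino alkoxides formed in the flask · 7 3-geranyl-2,4-bis(methoxymethoxy)benzaldehyde · 8 3-geranyl-2-hydroxy-4-(methoxymethoxy)benzaldehyde · 9 2-(2,2-dibromovinyl)-6-geranyl-5-(methoxymethoxy)phenol · 10 5-bromoresorcinol · 11 1-bromo-3,5-bis(methoxymethoxy)benzene · 12 aryllithium · 13 lithium borate · 14 3,5-bis(methoxymethoxy)phenylboronic acid · 15 2-bromobenzofuran formed in the flask · 16 tris-MOM 2-arylbenzofuran · 17 target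

## The problem

The target 17 is a 2-arylbenzofuran. Benzo ring A (C3a, C4–C7, C7a) is fused to furan ring B (O1, C2, C3), and resorcinol ring C (C1''–C6'') is attached at C2. Ring A is a contiguously 1,2,3,4-tetrasubstituted arene: C3a, C7a–O1, C7–geranyl and C6–OH follow one another. The geranyl chain must therefore sit on the carbon between the two oxygens of a resorcinol unit and not on the more accessible C5. There is no stereogenic centre, so no element of the molecule can control another. The only stereochemical feature is the E geometry of C2'=C3' in the geranyl chain, which has to be bought and then preserved. The chain limits the chemistry that can be used. Its two trisubstituted olefins and the doubly activated benzylic and allylic C1'H2 rule out hydrogenolysis, boron tribromide and strong protic or Lewis acids. Acid would add the 6-OH to C2'=C3' to give a chroman or cyclise the diene. The free triphenol is also air-sensitive in base, so the oxygens must stay masked until the end and the masks must come off gently. The enabling feature is C2 itself: it is bonded to O1 and to C1'' and doubly bonded to C3. C2 can therefore be the dibromo carbon of a 2-(2,2-dibromovinyl)phenol, with one bromide exchanged for O1 and the other for C1'' in a single flask, and C3 then traces back to an aldehyde carbon on ring A.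

## Retrosynthesis

**17 from 16.** Three O–CH2 acetal bonds are cut, giving the tris(methoxymethyl) ether 16. Methyl and benzyl ethers are excluded because their removal would destroy the geranyl chain. Aryl silyl ethers would not survive the organolithium and hot phosphate steps upstream. The MOM group also serves as the directing group that places the geranyl chain. The forward reaction must cleave three acetals with only catalytic acid, so that the 6-OH does not add to C2'=C3'.

**16 from 9 and 14, through 15.** O1–C2 and C2–C1'' are cut together. Dibromoolefin phenol 9 supplies ring A with C3 and C2, and boronic acid 14 supplies ring C. A cyclisation onto an alkyne would need a terminal 2-ethynylphenol that can close prematurely to a 2-unsubstituted benzofuran. An intramolecular Wittig closure would need benzylic halide and acid chloride chemistry that the geranyl chain would not tolerate. The gem-dibromide comes in one step from an aldehyde and carries both leaving groups on the carbon that needs two new bonds. The cut turns a tricyclic, fully substituted core into two benzene derivatives with every oxygen already in place. The forward step must close ring B at the single free hydroxyl to give 15 and then arylate the remaining C2–Br without double arylation.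

**14 from 11 and 10, through 12 and 13.** The C–B bond is cut back to aryl bromide 11, and the two acetals back to commercial 10. Bromine–lithium exchange gives 12 and borate trapping gives 13. This fixes boron at the position meta to both oxygens, which electrophilic or directed borylation of a resorcinol ether would not reach. The same MOM groups as in ring A allow one final deprotection.

**9 from 8.** The C3=C2 double bond is cut by a Ramirez dibromo-olefination of salicylaldehyde 8. This keeps the future O1 as a free hydroxyl and the future C3 as the aldehyde carbon. The olefination must tolerate the free, chelated phenol.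

**8 from 7.** One O–CH2 bond is cut, that of the acetal ortho to the aldehyde in 7. Differentiating the two oxygens at this stage costs one step. It relies on the only structural difference between them: the 2-oxygen can chelate a Lewis acid together with the carbonyl oxygen, and the 4-oxygen cannot. The reagent must be a non-protic Lewis acid so that the geranyl chain is left alone.

**7 from 2 and 3, through 4, 5 and 6.** The aryl–C1' bond at C3 is cut. Friedel–Crafts geranylation would attack C5 and needs acid. A Claisen route would deliver the reversed allyl unit. Directed metalation between two acetal oxygens is regiospecific for C3. The aldehyde of 2 is masked in the same flask as α-amino alkoxide 4, metalated to 5, allylated with 3 to 6 and released on work-up. The allylation must occur at the primary carbon of 3 with retention of the E olefin.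

**2 from 1.** Two O–CH2 bonds are cut, back to commercial 1, which already carries the ring A oxygens and the C3 carbon in the correct relationship.

## Roads not taken

**Alternative 1:** Ring A is taken apart completely (C4–C5, C5–C6, C7–C7a, C3a–C7a) into enynyl diazo ketone A1 and geranyl siloxyalkyne A2. In the forward Danheiser benzannulation, irradiation of A1 triggers a Wolff rearrangement to a vinylketene. This adds A2 in a [2+2] sense, and the cyclobutenone opens and closes by 6π electrocyclisation to give 2-alkynylphenol A3. A3 would then be cycloisomerised to the benzofuran and desilylated.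
- Merits: the tetrasubstitution pattern of ring A is fixed by construction and needs no directing group. The geranyl chain enters on an alkyne carbon, not by arene allylation. The silyl ethers come off with fluoride, which is kinder to the ortho-geranylphenol than the acetal cleavage of the chosen route. In these respects it is the better plan.
- Weak points: A1 and A2 each need several steps from commercial material. The photochemical step must work on a substrate with an extended enyne chromophore and two further olefins. A3 still needs a ring B closure and a deprotection, so the count is clearly higher.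
- Comparison: the chosen plan buys ring A ready-made and forms ring B and the biaryl bond in one flask. It answers the acid problem with catalytic acid and a non-protic fallback.

**Alternative 2:** The cut is C3a–C4 inside ring A, with the 2-arylfuran made first and carrying the enaminone side chain of A4. In the forward step, heating enolises the ketone towards C7, the dienol undergoes 6π electrocyclisation through the furan C3a=C7a bond, and loss of the amine aromatises ring A to A5.
- Merits: the 6-OH appears unprotected and needs no group of its own. The geranyl chain is installed by simple alkylation of a doubly activated carbon with 3. The remaining silyl ethers are fluoride-labile.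
- Weak points: the electrocyclisation must use a furan double bond as one of its three π components and needs the enol geometry that places the furan cis to the vinylogous amide. The high temperature required would expose a free ortho-geranylphenol to thermal cyclisation. A4 requires a 2,5-disubstituted furan to be built, extended and alkylated, which is a longer linear sequence than the whole of the chosen route.
- Comparison: it is more original and avoids all regiochemical questions on ring A. The chosen plan offers two commercial oxygenated arenes, a shorter sequence and a key step with direct precedent on simple substrates.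

**Alternative 3:** The cut is C1''–C2'' of ring C, which is folded from the hexane-1,3,5-trione chain of A6 in a biomimetic aldol reaction. In the forward step, aqueous hydroxide makes the terminal methyl carbon attack the benzofuran-2-yl ketone, and dehydration and enolisation give the free resorcinol A7.
- Merits: ring C arrives unprotected, so only one acetal remains to be cleaved at the end, against three in the chosen route. The step mirrors the biosynthetic logic.
- Weak points: rings A and B and the geranyl chain must be assembled first by chemistry of the same length as the chosen route up to 8, and the six-carbon chain then has to be added. The aldol must attack a conjugated, electron-rich and hence poorly electrophilic carbonyl in competition with pyranone formation and retro-Claisen cleavage. A7 is an air-sensitive resorcinol generated in hot base.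
- Comparison: the chosen plan gives up the saving in deprotections but buys ring C for two simple steps and avoids building a benzene ring that is commercially available.

Key step: step 7

Assumption: the SMILES defines the target; the C7 substituent is the (E)-geranyl group and the molecule has no stereogenic centre, so only this olefin geometry has to be carried through.

## Route

Step 1
Reactants: 1 2,4-dihydroxybenzaldehyde
Product: 2 2,4-bis(methoxymethoxy)benzaldehyde
Conditions: NaH (2.5 equiv), MOMCl (2.5 equiv), DMF, 0 °C → rt
Reagents that add atoms: chloromethyl methyl ether (MOMCl), COCCl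
Why: Williamson-type O-alkylation of both phenoxides by the chloromethyl ether; the strong base is needed because the 2-OH is hydrogen-bonded to the aldehyde and reacts sluggishly with carbonate or amine bases.

Step 2
Reactants: 2 2,4-bis(methoxymethoxy)benzaldehyde; 3 geranyl bromide [(2E)-1-bromo-3,7-dimethylocta-2,6-diene]
Product: 7 3-geranyl-2,4-bis(methoxymethoxy)benzaldehyde, via lithium α-amino alkoxide 4 (not isolated), via 3-lithio α-amino alkoxide 5 (not isolated), via 3-geranyl α-amino alkoxide 6 (not isolated)
Conditions: lithium 4-methylpiperazin-1-ide (from 1-methylpiperazine and n-BuLi), THF, −20 °C; then n-BuLi (1.5 equiv), −20 → 0 °C; then CuI (10 mol %), 3, −40 °C → rt; H2O quench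
Reagents that add atoms: none
Why: Addition of the lithium amide masks the aldehyde in situ as α-amino alkoxide 4 (racemic at the aminal carbon, which is lost again); directed ortho-metalation then occurs at C3, the position flanked by both acetal oxygens, because the piperazine-derived alkoxide is only a weak director and leaves C6 alone. Copper-catalysed SN2 allylation of aryllithium 5 by the primary allylic bromide keeps the E olefin, and water collapses 6 to the aldehyde.

Step 3
Reactants: 7 3-geranyl-2,4-bis(methoxymethoxy)benzaldehyde
Product: 8 3-geranyl-2-hydroxy-4-(methoxymethoxy)benzaldehyde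
Conditions: MgBr2·OEt2 (3 equiv), CH2Cl2–Et2O, 0 °C → rt; H2O
Reagents that add atoms: none
Why: Chelation-controlled Lewis acid cleavage of an acetal ether: magnesium bridges the carbonyl oxygen and the ortho aryl oxygen in a six-membered chelate, bromide opens the activated O–CH2 bond, and the 4-acetal, which cannot chelate, stays. The reaction type is the known selective dealkylation of ortho-alkoxy aryl carbonyl compounds by magnesium halides, and the absence of protic acid protects the geranyl chain.

Step 4
Reactants: 8 3-geranyl-2-hydroxy-4-(methoxymethoxy)benzaldehyde
Product: 9 2-(2,2-dibromovinyl)-6-geranyl-5-(methoxymethoxy)phenol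
Conditions: CBr4 (2 equiv), PPh3 (4 equiv), Et3N (1 equiv), CH2Cl2, 0 °C
Reagents that add atoms: carbon tetrabromide, BrC(Br)(Br)Br
Why: Ramirez olefination (first stage of the Corey–Fuchs sequence): the dibromomethylene ylide formed from PPh3 and CBr4 converts the aldehyde into the gem-dibromoalkene by a Wittig reaction; salicylaldehydes are olefinated directly when an amine buffers the HBr released by reversible phosphonylation of the phenol, which also protects the acetal and the olefins.

Step 5
Reactants: 10 5-bromoresorcinol (5-bromobenzene-1,3-diol)
Product: 11 1-bromo-3,5-bis(methoxymethoxy)benzene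
Conditions: NaH (2.4 equiv), MOMCl (2.4 equiv), DMF, 0 °C → rt
Reagents that add atoms: chloromethyl methyl ether (MOMCl), COCCl
Why: Williamson-type acetal protection of both phenols; the aryl bromide is inert under these conditions.

Step 6
Reactants: 11 1-bromo-3,5-bis(methoxymethoxy)benzene
Product: 14 3,5-bis(methoxymethoxy)phenylboronic acid, via 3,5-bis(methoxymethoxy)phenyllithium 12 (not isolated), via lithium aryltriisopropoxyborate 13 (not isolated)
Conditions: n-BuLi, THF, −78 °C; B(OiPr)3, −78 °C → rt; 1 M HCl to pH 5, 0 °C
Reagents that add atoms: triisopropyl borate, CC(C)OB(OC(C)C)OC(C)C; water, O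
Why: Bromine–lithium exchange at −78 °C is faster than ortho-deprotonation next to the acetals, the aryllithium is trapped as the borate, and brief cold hydrolysis at pH 5 releases the boronic acid without touching the MOM ethers.

Step 7
Reactants: 9 2-(2,2-dibromovinyl)-6-geranyl-5-(methoxymethoxy)phenol; 14 3,5-bis(methoxymethoxy)phenylboronic acid
Product: 16 7-geranyl-6-(methoxymethoxy)-2-[3,5-bis(methoxymethoxy)phenyl]benzofuran, via 2-bromo-7-geranyl-6-(methoxymethoxy)benzofuran 15 (not isolated)
Conditions: CuI (10 mol %), K3PO4 (4 equiv), THF, 80 °C (sealed tube); then 14 (1.5 equiv), Pd(PPh3)4 (5 mol %), H2O, 80 °C, same flask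
Reagents that add atoms: none
Why: The reaction type is the known tandem of copper-catalysed intramolecular O-vinylation of a 2-(2,2-dibromovinyl)phenol (an Ullmann-type C–O coupling) with Suzuki–Miyaura coupling of the resulting 2-bromobenzofuran. K3PO4 forms the phenoxide of 9, which binds monovalent copper; the C–Br bond cis to the arene, the only one within reach of the oxygen, is engaged and C–O bond formation gives O1–C2 and 2-bromobenzofuran 15. Ring B thus closes in a formally 5-endo-trig mode at the dibromo carbon, which is feasible because the bond is made by substitution at a metal-activated vinylic bromide and not by conjugate addition, and aromatisation to the furan drives it. Zerovalent palladium then inserts into the C2–Br bond of 15, the boronate formed from 14 and phosphate transmetalates, and reductive elimination forms C2–C1''. No stereocentre is created. The site of ring closure is fixed because the hydroxyl on the future C7a is the only free one, the 6-oxygen being an acetal; should palladium couple the bromide trans to the arene before the ring has closed, the resulting bromostilbene still cyclises to 16, so both orders converge. The one selectivity that matters is avoidance of double arylation of the gem-dibromide, and it is secured by letting the copper-mediated closure finish before 14 and Pd(PPh3)4 are added to the same flask. The geranyl olefins carry no leaving group and lie far from C2, the MOM acetals are inert to phosphate, and 14 has no ortho substituent that would favour protodeboronation.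

Step 8
Reactants: 16 7-geranyl-6-(methoxymethoxy)-2-[3,5-bis(methoxymethoxy)phenyl]benzofuran
Product: 17 7-geranyl-2-(3,5-dihydroxyphenyl)benzofuran-6-ol (the target, mulberrofuran L)
Conditions: conc. HCl (cat.), MeOH, 40 °C
Reagents that add atoms: none
Why: Acid-catalysed transacetalisation of the three aryl MOM ethers to methanol (released as dimethoxymethane); catalytic acid at moderate temperature is the standard way of unmasking prenylated and geranylated phenols and should be mild enough that the 6-OH does not add to C2'=C3'.

## Compound list

1 | 2,4-dihydroxybenzaldehyde | O=Cc1ccc(O)cc1O | starting material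
2 | 2,4-bis(methoxymethoxy)benzaldehyde | COCOc1ccc(C=O)c(OCOC)c1 | intermediate
3 | geranyl bromide, (2E)-1-bromo-3,7-dimethylocta-2,6-diene | CC(C)=CCC/C(C)=C/CBr | starting material
4 | lithium [2,4-bis(methoxymethoxy)phenyl](4-methylpiperazin-1-yl)methanolate (racemic) | COCOc1ccc(C(O[Li])N2CCN(C)CC2)c(OCOC)c1 | intermediate (not isolated)
5 | lithium [3-lithio-2,4-bis(methoxymethoxy)phenyl](4-methylpiperazin-1-yl)methanolate (racemic) | COCOc1ccc(C(O[Li])N2CCN(C)CC2)c(OCOC)c1[Li] | intermediate (not isolated)
6 | lithium [3-geranyl-2,4-bis(methoxymethoxy)phenyl](4-methylpiperazin-1-yl)methanolate (racemic, E olefin) | COCOc1ccc(C(O[Li])N2CCN(C)CC2)c(OCOC)c1C/C=C(\C)CCC=C(C)C | intermediate (not isolated)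
7 | 3-geranyl-2,4-bis(methoxymethoxy)benzaldehyde | COCOc1ccc(C=O)c(OCOC)c1C/C=C(\C)CCC=C(C)C | intermediate
8 | 3-geranyl-2-hydroxy-4-(methoxymethoxy)benzaldehyde | COCOc1ccc(C=O)c(O)c1C/C=C(\C)CCC=C(C)C | intermediate
9 | 2-(2,2-dibromovinyl)-6-geranyl-5-(methoxymethoxy)phenol | COCOc1ccc(C=C(Br)Br)c(O)c1C/C=C(\C)CCC=C(C)C | intermediate
10 | 5-bromoresorcinol | Oc1cc(O)cc(Br)c1 | starting material
11 | 1-bromo-3,5-bis(methoxymethoxy)benzene | COCOc1cc(Br)cc(OCOC)c1 | intermediate
12 | 3,5-bis(methoxymethoxy)phenyllithium | [Li]c1cc(OCOC)cc(OCOC)c1 | intermediate (not isolated)
13 | lithium [3,5-bis(methoxymethoxy)phenyl]triisopropoxyborate | [Li+].CC(C)O[B-](OC(C)C)(OC(C)C)c1cc(OCOC)cc(OCOC)c1 | intermediate (not isolated)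
14 | 3,5-bis(methoxymethoxy)phenylboronic acid | COCOc1cc(OCOC)cc(B(O)O)c1 | intermediate
15 | 2-bromo-7-geranyl-6-(methoxymethoxy)benzofuran | COCOc1ccc2cc(Br)oc2c1C/C=C(\C)CCC=C(C)C | intermediate (not isolated)
16 | 7-geranyl-6-(methoxymethoxy)-2-[3,5-bis(methoxymethoxy)phenyl]benzofuran | COCOc1ccc2cc(-c3cc(OCOC)cc(OCOC)c3)oc2c1C/C=C(\C)CCC=C(C)C | intermediate
17 | 7-geranyl-2-(3,5-dihydroxyphenyl)benzofuran-6-ol (mulberrofuran L) | CC(C)=CCC/C(C)=C/Cc1c(O)ccc2cc(-c3cc(O)cc(O)c3)oc12 | target

## Step count and risk

Total step count: 8. Longest linear sequence: 6 (steps 1, 2, 3, 4, 7, 8); steps 5 and 6 form the two-step side branch to 14.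

**Step 7 (key step).** The phenoxide of 9 is flanked by the geranyl CH2 and the vinyl group, so ring closure may be slow. Base-induced loss of HBr to a bromoalkyne, reduction of the C2–Br bond of 15, or coupling of both bromides could then compete. Fallback: setting out from 8, a Seyferth–Gilbert homologation with the Ohira–Bestmann reagent (K2CO3, MeOH) would give 2-ethynyl-6-geranyl-5-(methoxymethoxy)phenol F1. Sonogashira coupling of F1 with bromide 11 (Pd(PPh3)2Cl2, CuI, Et3N, DMF, 80 °C) would give diarylalkyne 2-{[3,5-bis(methoxymethoxy)phenyl]ethynyl}-6-geranyl-5-(methoxymethoxy)phenol F2. F2 closes 5-endo-dig under the same copper and amine conditions and returns to the route at 16. The same two bonds are formed and step 6 is not needed. It is held in reserve because a terminal 2-ethynylphenol can cyclise before it couples and 11 is an electron-rich, slow coupling partner.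

**Step 2.** Metalation of 4 may be incomplete. Excess butyllithium may consume 3. Allylation may partly follow the SN2' course and give the tertiary (linalyl-type) isomer. If the amino alkoxide reverts, butyllithium adds to the aldehyde. Fallback: setting out from 3 and resorcinol, protection gives 1,3-bis(methoxymethoxy)benzene F3. Lithiation of F3 between the oxygens and allylation with 3 (n-BuLi, THF, 0 °C; CuI cat.) gives 2-geranyl-1,3-bis(methoxymethoxy)benzene F4. A second ortho-lithiation (n-BuLi, TMEDA) with DMF quench rejoins the route at 7. No carbonyl has to be masked there, at the price of one more step and of possible deprotonation at the benzylic and allylic CH2.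

**Step 3.** Cleavage may stop short or go on to remove the 4-acetal as well. The magnesium phenoxide, once formed, may add to the neighbouring olefin. Fallback: setting out from 1 and 3, direct C-alkylation of the phenoxide in aqueous KOH gives 3-geranyl-2,4-dihydroxybenzaldehyde F5. Regioselectivity and efficiency are expected to be modest, since C5- and O-alkylation compete. Selective protection of the non-chelated 4-OH (MOMCl, K2CO3, acetone, rt) then returns to the route at 8, replacing steps 1 to 3 and relying on selective protection in place of selective deprotection.

**Step 4.** The free phenol may be phosphonylated or brominated by the phosphorus(V) bromide by-product, and HBr set free may cleave the acetal or close a chroman. Fallback: setting out from 8, silylation (TBSCl, imidazole, DMF) gives 2-(tert-butyldimethylsilyloxy)-3-geranyl-4-(methoxymethoxy)benzaldehyde F6. Ramirez olefination (CBr4, PPh3, CH2Cl2, 0 °C) gives the silyl ether of the dibromoolefin F7. Bu4NF in THF at 0 °C returns to the route at 9.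

**Step 8.** Protonation of C2'=C3' may lead to attack by the 6-OH (chroman formation), or methanol may add to the terminal olefin, before all three acetals are gone. Fallback: setting out from 16, treatment with triethylsilyl triflate and 2,2'-bipyridyl in CH2Cl2 at 0 °C exchanges the aryl acetals for silyl ethers without protic acid and gives the tris(triethylsilyl) ether F8. Bu4NF buffered with AcOH in THF then returns to the route at 17.

## Further compounds

F1 | step 7 | 2-ethynyl-6-geranyl-5-(methoxymethoxy)phenol | COCOc1ccc(C#C)c(O)c1C/C=C(\C)CCC=C(C)C
F2 | step 7 | 2-{[3,5-bis(methoxymethoxy)phenyl]ethynyl}-6-geranyl-5-(methoxymethoxy)phenol | COCOc1ccc(C#Cc2cc(OCOC)cc(OCOC)c2)c(O)c1C/C=C(\C)CCC=C(C)C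
F3 | step 2 | 1,3-bis(methoxymethoxy)benzene | COCOc1cccc(OCOC)c1
F4 | step 2 | 2-geranyl-1,3-bis(methoxymethoxy)benzene | COCOc1cccc(OCOC)c1C/C=C(\C)CCC=C(C)C
F5 | step 3 | 3-geranyl-2,4-dihydroxybenzaldehyde | O=Cc1ccc(O)c(C/C=C(\C)CCC=C(C)C)c1O
F6 | step 4 | 2-(tert-butyldimethylsilyloxy)-3-geranyl-4-(methoxymethoxy)benzaldehyde | COCOc1ccc(C=O)c(O[Si](C)(C)C(C)(C)C)c1C/C=C(\C)CCC=C(C)C
F7 | step 4 | tert-butyl[2-(2,2-dibromovinyl)-6-geranyl-5-(methoxymethoxy)phenoxy]dimethylsilane | COCOc1ccc(C=C(Br)Br)c(O[Si](C)(C)C(C)(C)C)c1C/C=C(\C)CCC=C(C)C
F8 | step 8 | 7-geranyl-6-(triethylsilyloxy)-2-[3,5-bis(triethylsilyloxy)phenyl]benzofuran | CC[Si](CC)(CC)Oc1cc(O[Si](CC)(CC)CC)cc(-c2cc3ccc(O[Si](CC)(CC)CC)c(C/C=C(\C)CCC=C(C)C)c3o2)c1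
A1 | alternative 1 | (3E)-1-diazo-6-[3,5-bis(triisopropylsilyloxy)phenyl]hex-3-en-5-yn-2-one | [N-]=[N+]=CC(=O)/C=C/C#Cc1cc(O[Si](C(C)C)(C(C)C)C(C)C)cc(O[Si](C(C)C)(C(C)C)C(C)C)c1
A2 | alternative 1 | {[(4E)-5,9-dimethyldeca-4,8-dien-1-yn-1-yl]oxy}triisopropylsilane | CC(C)=CCC/C(C)=C/CC#CO[Si](C(C)C)(C(C)C)C(C)C
A3 | alternative 1 | 2-{[3,5-bis(triisopropylsilyloxy)phenyl]ethynyl}-6-geranyl-5-(triisopropylsilyloxy)phenol | CC(C)=CCC/C(C)=C/Cc1c(O)c(C#Cc2cc(O[Si](C(C)C)(C(C)C)C(C)C)cc(O[Si](C(C)C)(C(C)C)C(C)C)c2)ccc1O[Si](C(C)C)(C(C)C)C(C)C
A4 | alternative 2 | (1E,6E)-4-{5-[3,5-bis(tert-butyldimethylsilyloxy)phenyl]furan-2-yl}-1-(dimethylamino)-7,11-dimethyldodeca-1,6,10-trien-3-one (racemic) | CN(C)/C=C/C(=O)C(C/C=C(\C)CCC=C(C)C)c1ccc(-c2cc(O[Si](C)(C)C(C)(C)C)cc(O[Si](C)(C)C(C)(C)C)c2)o1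
A5 | alternative 2 | 7-geranyl-2-[3,5-bis(tert-butyldimethylsilyloxy)phenyl]benzofuran-6-ol | CC(C)=CCC/C(C)=C/Cc1c(O)ccc2cc(-c3cc(O[Si](C)(C)C(C)(C)C)cc(O[Si](C)(C)C(C)(C)C)c3)oc12
A6 | alternative 3 | 1-[7-geranyl-6-(methoxymethoxy)benzofuran-2-yl]hexane-1,3,5-trione | CC(=O)CC(=O)CC(=O)c1cc2ccc(OCOC)c(C/C=C(\C)CCC=C(C)C)c2o1
A7 | alternative 3 | 5-[7-geranyl-6-(methoxymethoxy)benzofuran-2-yl]benzene-1,3-diol | Oc1cc(O)cc(-c2cc3ccc(OCOC)c(C/C=C(\C)CCC=C(C)C)c3o2)c1
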